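**Retrosynthetic overview**

- Artonin C ⇐ heptakis-MOM ether 31. Ring A is aromatised last from a 2-cinnamoyl dione enol ether (selenoxide elimination), the ring B ketone comes from a Weinreb amide and an aryllithium, and the chalcone arm from an aldol, all built on acid 13.
- Acid 13 ⇐ bridged lactone 11 + cyclohexane-1,3-dione: zerovalent palladium ionises the allylic C1–O bond and the dione enters at C3 on the face of the C4 carboxyl.
- Lactone 11 ⇐ bromolactone 10 ⇐ 3-bromo-6-methyl-2-pyrone 5 + 2,4-bis(methoxymethoxy)styrene 8 by [4+2], forming C4–C5 and C1–C6.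
- Feature: in the central cyclohexene (C1 methyl-bearing alkene carbon, C2 alkene CH, C3 ring A, C4 aroyl, C5 ring C, C6 CH2), C1 and C4 stand 1,4 to each other. The C4 acyl carbon can therefore be tied through oxygen to C1; this C(=O)–O bridge is the O1–C2 unit of a 6-methyl-2-pyrone, and its allylic C1–O bond is the leaving group that later brings ring A to C3 cis to C4.
- Ring order: ring C (bought) → central carbocycle (step 6) → ring A carbocycle attached (step 9) and aromatised (step 19); rings B and D arrive as arenes (steps 18 and 13).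

Key step: step 6

Remark on the chemistry: a 3-bromo-2-pyrone offers a Lewis acid only its carbonyl oxygen, so no chiral catalyst is counted on; the cycloadduct is made as the racemate and the wanted antipode is taken by resolution in step 7.

**Route**

Step 1
Reactants: 1 4-hydroxy-6-methyl-2H-pyran-2-one
Product: 2 4-bromo-6-methyl-2H-pyran-2-one
Conditions: Bu4NBr, P2O5, toluene, 100 °C
Reagents that add atoms: tetrabutylammonium bromide, CCCC[N+](CCCC)(CCCC)CCCC.[Br-]
Why: Dehydrative bromination of a vinylogous acid: P2O5 turns the C4 hydroxyl into a phosphate that bromide displaces by addition–elimination, a known conversion of 4-hydroxy-2-pyrones into 4-bromo-2-pyrones.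

Step 2
Reactants: 2 4-bromo-6-methyl-2H-pyran-2-one
Product: 3 6-methyl-2H-pyran-2-one
Conditions: Zn dust, AcOH, rt
Reagents that add atoms: none
Why: Reductive dehalogenation: the 4-bromopyrone is a vinylogous acyl bromide, so zinc in acetic acid should replace the halogen by hydrogen through electron transfer and protonation without reducing the pyrone ring.

Step 3
Reactants: 3 6-methyl-2H-pyran-2-one
Product: 5 3-bromo-6-methyl-2H-pyran-2-one, via dibromide 4 (not isolated)
Conditions: Br2, CH2Cl2, dark, 0 °C → rt; then Et3N, 0 °C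
Reagents that add atoms: bromine, BrBr
Why: Bromination–dehydrobromination as used for 3-bromo-2-pyrone itself: ionic addition of bromine across C3–C4 and base-induced loss of HBr through the acidic H3 should leave bromine at C3, and light is excluded because the radical pathway leads to the 5-bromo isomer.

Step 4
Reactants: 6 2,4-dihydroxybenzaldehyde
Product: 7 2,4-bis(methoxymethoxy)benzaldehyde
Conditions: MOMCl, iPr2NEt, CH2Cl2, 0 °C → rt
Reagents that add atoms: chloromethyl methyl ether, COCCl
Why: O-Alkylation of both phenols (Williamson-type acetal formation) under amine base, the aldehyde being inert.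

Step 5
Reactants: 7 2,4-bis(methoxymethoxy)benzaldehyde
Product: 8 2,4-bis(methoxymethoxy)-1-vinylbenzene
Conditions: Ph3PCH3Br, KOtBu, THF, 0 °C → rt
Reagents that add atoms: methyltriphenylphosphonium bromide, C[P+](c1ccccc1)(c1ccccc1)c1ccccc1.[Br-]
Why: Wittig methylenation with the non-stabilised ylide, to which aryl MOM ethers are inert.

Step 6
Reactants: 5 3-bromo-6-methyl-2H-pyran-2-one; 8 2,4-bis(methoxymethoxy)-1-vinylbenzene
Product: 9 racemic endo 4-bromo-5-[2,4-bis(methoxymethoxy)phenyl]-1-methyl-2-oxabicyclo[2.2.2]oct-7-en-3-one (aryl anti to the lactone bridge)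
Conditions: 8 (2 equiv), BHT (cat.), toluene (2 M), 90 °C, sealed tube
Reagents that add atoms: none
Why: The reaction is a concerted but asynchronous inverse-electron-demand [4+2] cycloaddition between the LUMO of the bromopyrone and the HOMO of the electron-rich styrene, the bond from the styrene CH2 to pyrone C6 running ahead of the bond from the benzylic carbon to pyrone C3. The closest known reaction type is the thermal Diels–Alder addition of 3-bromo- and 3,5-dibromo-2-pyrones to styrenes and vinyl ethers, which gives isolable 5-substituted 2-oxabicyclo[2.2.2]oct-7-en-3-ones. The one ring closed is the six-membered carbocycle (future C1–C6), formed in a single intermolecular step by the bonds C4–C5 and C1–C6; it appears as a bridged bicycle because the lactone is kept. C1 and C4 are bridgeheads whose relative configuration is fixed by suprafacial addition across the diene, and C5 is set by the endo transition state, in which the aryl group lies under the diene carbons that become the alkene bridge and so ends anti to the lactone; absolute configuration is not controlled here and the racemate results. The step needs regioselectivity (aryl next to the brominated bridgehead), which follows from the large LUMO coefficient at pyrone C6 and the large HOMO coefficient at the styrene terminus, and endo selectivity, which is usual for this pyrone class. Bromine lowers the pyrone LUMO enough for reaction at 90 °C, below the range in which such bridged lactones lose CO2.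

Step 7
Reactants: 9 racemic endo bromolactone
Product: 10 (1S,4R,5R)-4-bromo-5-[2,4-bis(methoxymethoxy)phenyl]-1-methyl-2-oxabicyclo[2.2.2]oct-7-en-3-one
Conditions: preparative SFC, amylose tris(3,5-dimethylphenylcarbamate) phase, CO2/iPrOH
Reagents that add atoms: none
Why: Resolution by chromatography on a chiral stationary phase, in which no bond is made or broken: the rigid enantiomers should separate on a polysaccharide carbamate phase, and the bromine atom allows the (1S,4R,5R) antipode to be identified by anomalous-dispersion X-ray analysis.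

Step 8
Reactants: 10 (1S,4R,5R)-bromolactone
Product: 11 (1S,4S,5S)-5-[2,4-bis(methoxymethoxy)phenyl]-1-methyl-2-oxabicyclo[2.2.2]oct-7-en-3-one
Conditions: Bu3SnH, AIBN (cat.), benzene, 80 °C
Reagents that add atoms: none
Why: Radical chain dehalogenation: the stannyl radical abstracts the bridgehead bromine next to the lactone carbonyl, and the pyramidal bridgehead radical takes hydrogen from Bu3SnH with the skeleton and all three stereocentres unchanged.

Step 9
Reactants: 11 (1S,4S,5S)-lactone; 12 cyclohexane-1,3-dione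
Product: 13 (1R,2S,6S)-6-[2,4-bis(methoxymethoxy)phenyl]-2-(2-hydroxy-6-oxocyclohex-1-en-1-yl)-4-methylcyclohex-3-ene-1-carboxylic acid
Conditions: Pd(PPh3)4 (5 mol %), 12 (1.5 equiv), THF, 50 °C
Reagents that add atoms: none
Why: Tsuji–Trost allylic alkylation of a bridged vinyl lactone: zerovalent palladium ionises the tertiary allylic C1–O bond with inversion, the carboxylate set free deprotonates the dione, and the soft enolate attacks the less substituted allyl terminus C3 anti to palladium, so that the ring A precursor enters cis to the C4 carboxyl (net retention) and the alkene is left at C1=C2, any O-allylated dione re-ionising to the C-alkylated product.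

Step 10
Reactants: 13 acid
Product: 15 (1R,2S,6S)-6-[2,4-bis(methoxymethoxy)phenyl]-2-(2-hydroxy-6-oxocyclohex-1-en-1-yl)-N-methoxy-N,4-dimethylcyclohex-3-ene-1-carboxamide, via enol lactone 14 (not isolated)
Conditions: EDC·HCl, CH2Cl2, 0 °C → rt; then MeNHOMe·HCl, iPr2NEt, rt
Reagents that add atoms: N,O-dimethylhydroxylamine hydrochloride, CNOC.Cl
Why: Carbodiimide dehydration closes the cis-disposed acid onto the dione enol as a six-membered enol lactone, a vinylogous anhydride that the amine opens at the acyl carbon (acyl transfer) to give the Weinreb amide and the free dione without enolising C4.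

Step 11
Reactants: 15 Weinreb amide
Product: 16 (1R,2S,6S)-6-[2,4-bis(methoxymethoxy)phenyl]-N-methoxy-2-[2-(methoxymethoxy)-6-oxocyclohex-1-en-1-yl]-N,4-dimethylcyclohex-3-ene-1-carboxamide
Conditions: MOMCl, iPr2NEt, CH2Cl2, 0 °C
Reagents that add atoms: chloromethyl methyl ether, COCCl
Why: O-Alkylation of the acidic enol by the hard electrophile MOMCl gives the vinylogous ester, and because the two dione oxygens are equivalent a single isomer is expected.

Step 12
Reactants: 7 2,4-bis(methoxymethoxy)benzaldehyde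
Product: 17 (E)-3-[2,4-bis(methoxymethoxy)phenyl]prop-2-enal
Conditions: Ph3P=CHCHO, toluene, 80 °C
Reagents that add atoms: (triphenylphosphoranylidene)acetaldehyde, O=CC=P(c1ccccc1)(c1ccccc1)c1ccccc1
Why: Wittig olefination with a stabilised formyl ylide, which should give the (E)-enal.

Step 13
Reactants: 16 vinylogous ester; 17 enal
Product: 19 (1R,2S,6S)-6-[2,4-bis(methoxymethoxy)phenyl]-2-{5-[(E)-3-[2,4-bis(methoxymethoxy)phenyl]-1-hydroxyprop-2-en-1-yl]-2-(methoxymethoxy)-6-oxocyclohex-1-en-1-yl}-N-methoxy-N,4-dimethylcyclohex-3-ene-1-carboxamide (mixture of epimers at the two new centres), via lithium enolate 18 (not isolated)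
Conditions: LiN(iPr)2, THF, −78 °C; then 17, −78 °C; aq NH4Cl
Reagents that add atoms: none
Why: Kinetic deprotonation of the vinylogous ester at its α′-CH2 (Stork–Danheiser-type enolate) followed by 1,2-aldol addition to the enal, the hindered C4–H of the Weinreb amide being far less acidic; the two new centres are uncontrolled and are erased in steps 14 and 19.

Step 14
Reactants: 19 aldol adduct
Product: 20 (1R,2S,6S)-6-[2,4-bis(methoxymethoxy)phenyl]-2-{5-[(E)-3-[2,4-bis(methoxymethoxy)phenyl]prop-2-enoyl]-6-hydroxy-2-(methoxymethoxy)cyclohexa-1,5-dien-1-yl}-N-methoxy-N,4-dimethylcyclohex-3-ene-1-carboxamide (enol form of the β-diketone)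
Conditions: DMP (1.2 equiv), NaHCO3, CH2Cl2, 0 °C
Reagents that add atoms: none
Why: Dess–Martin oxidation of the allylic β-hydroxy ketone to the enolised β-diketone, buffered to spare the acid-labile cinnamyl alcohol and enol acetal and limited in oxidant to avoid tricarbonyl formation.

Step 15
Reactants: 21 2-iodobenzene-1,3-diol
Product: 22 2-iodo-1,3-bis(methoxymethoxy)benzene
Conditions: MOMCl, iPr2NEt, CH2Cl2, 0 °C → rt
Reagents that add atoms: chloromethyl methyl ether, COCCl
Why: O-Alkylation of both phenols with MOMCl under amine base.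

Step 16
Reactants: 23 3-methylbut-1-yne
Product: 24 (E)-4,4,5,5-tetramethyl-2-(3-methylbut-1-en-1-yl)-1,3,2-dioxaborolane
Conditions: pinacolborane, Cp2Zr(H)Cl (5 mol %), Et3N (10 mol %), neat, 60 °C, sealed
Reagents that add atoms: pinacolborane, CC1(C)OBOC1(C)C
Why: Zirconocene-catalysed syn-hydroboration of a terminal alkyne places boron at the terminus and fixes the (E)-geometry.

Step 17
Reactants: 22 aryl iodide; 24 alkenylboronate
Product: 25 1,3-bis(methoxymethoxy)-2-[(E)-3-methylbut-1-en-1-yl]benzene
Conditions: Pd(OAc)2 (5 mol %), SPhos (10 mol %), K3PO4, toluene/H2O, 90 °C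
Reagents that add atoms: none
Why: Suzuki–Miyaura coupling with retention of alkene geometry, a biaryl dialkylphosphine ligand being chosen because the iodide is flanked by two ortho alkoxy groups.

Step 18
Reactants: 20 β-diketone Weinreb amide; 25 arene
Product: 28 {(1R,2S,6S)-6-[2,4-bis(methoxymethoxy)phenyl]-2-{5-[(E)-3-[2,4-bis(methoxymethoxy)phenyl]prop-2-enoyl]-6-hydroxy-2-(methoxymethoxy)cyclohexa-1,5-dien-1-yl}-4-methylcyclohex-3-en-1-yl}{2,4-bis(methoxymethoxy)-3-[(E)-3-methylbut-1-en-1-yl]phenyl}methanone, via aryllithium 26 (not isolated), via lithium diketonate 27 (not isolated)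
Conditions: 25 (1.6 equiv): n-BuLi (1.5 equiv), TMEDA, THF, 0 °C; 20: LiN(SiMe3)2 (1.05 equiv), THF, −78 °C; mix, −78 → 0 °C; aq NH4Cl
Reagents that add atoms: none
Why: Directed ortho-lithiation of the symmetric arene gives a single aryllithium, which adds to the Weinreb amide to form a chelated tetrahedral adduct that releases the ketone only on work-up (Weinreb ketone synthesis), while the β-diketone is masked as its lithium enolate and C4 is not epimerised because the ketone never meets base.

Step 19
Reactants: 28 aryl ketone β-diketone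
Product: 31 (E)-1-{3-[(1S,5S,6R)-6-{2,4-bis(methoxymethoxy)-3-[(E)-3-methylbut-1-en-1-yl]benzoyl}-5-[2,4-bis(methoxymethoxy)phenyl]-3-methylcyclohex-2-en-1-yl]-2-hydroxy-4-(methoxymethoxy)phenyl}-3-[2,4-bis(methoxymethoxy)phenyl]prop-2-en-1-one, via selenide 29 (not isolated), via selenoxide 30 (not isolated)
Conditions: PhSeCl, pyridine, CH2Cl2, 0 °C; then mCPBA (1.0 equiv), −78 °C; then iPr2NH, → rt
Reagents that add atoms: none
Why: Reich selenoxide route to a phenol: selenenylation of the β-diketone at its central carbon, oxidation and syn-elimination should give a cyclohexadienone that tautomerises to aromatic ring A with the cinnamoyl group ortho to the new hydroxyl, the amine trapping PhSeOH so that the alkenes are not attacked.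

Step 20
Reactants: 31 artonin C heptakis(methoxymethyl) ether
Product: 32 artonin C
Conditions: 3 M aq HCl, MeOH/THF, rt → 40 °C
Reagents that add atoms: none
Why: Acid-catalysed acetal exchange to methanol removes all seven MOM groups, the mild temperature being chosen to avoid chalcone–flavanone isomerisation and ether formation between phenols and the two alkenes.

**Compound list**

1 | 4-hydroxy-6-methyl-2H-pyran-2-one | Cc1cc(O)cc(=O)o1 | starting material
2 | 4-bromo-6-methyl-2H-pyran-2-one | Cc1cc(Br)cc(=O)o1 | intermediate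
3 | 6-methyl-2H-pyran-2-one | Cc1cccc(=O)o1 | intermediate
4 | 3,4-dibromo-6-methyl-3,4-dihydro-2H-pyran-2-one (not isolated) | CC1=CC(Br)C(Br)C(=O)O1 | intermediate
5 | 3-bromo-6-methyl-2H-pyran-2-one | Cc1ccc(Br)c(=O)o1 | intermediate
6 | 2,4-dihydroxybenzaldehyde | O=Cc1ccc(O)cc1O | starting material
7 | 2,4-bis(methoxymethoxy)benzaldehyde | O=Cc1ccc(OCOC)cc1OCOC | intermediate
8 | 2,4-bis(methoxymethoxy)-1-vinylbenzene | C=Cc1ccc(OCOC)cc1OCOC | intermediate
9 | racemic endo 4-bromo-5-[2,4-bis(methoxymethoxy)phenyl]-1-methyl-2-oxabicyclo[2.2.2]oct-7-en-3-one (1:1 mixture of enantiomers) | C[C@]12C=C[C@](Br)(C(=O)O1)[C@@H](c1ccc(OCOC)cc1OCOC)C2.C[C@@]12C=C[C@@](Br)(C(=O)O1)[C@H](c1ccc(OCOC)cc1OCOC)C2 | intermediate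
10 | (1S,4R,5R)-4-bromo-5-[2,4-bis(methoxymethoxy)phenyl]-1-methyl-2-oxabicyclo[2.2.2]oct-7-en-3-one | C[C@]12C=C[C@](Br)(C(=O)O1)[C@@H](c1ccc(OCOC)cc1OCOC)C2 | intermediate
11 | (1S,4S,5S)-5-[2,4-bis(methoxymethoxy)phenyl]-1-methyl-2-oxabicyclo[2.2.2]oct-7-en-3-one | C[C@]12C=C[C@H](C(=O)O1)[C@@H](c1ccc(OCOC)cc1OCOC)C2 | intermediate
12 | cyclohexane-1,3-dione | O=C1CCCC(=O)C1 | starting material
13 | (1R,2S,6S)-6-[2,4-bis(methoxymethoxy)phenyl]-2-(2-hydroxy-6-oxocyclohex-1-en-1-yl)-4-methylcyclohex-3-ene-1-carboxylic acid | CC1=C[C@H](C2=C(O)CCCC2=O)[C@H](C(=O)O)[C@@H](c2ccc(OCOC)cc2OCOC)C1 | intermediate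
14 | cis-fused enol lactone, (6aR,7S,10aS)-7-[2,4-bis(methoxymethoxy)phenyl]-9-methyl-3,4,6a,7,8,10a-hexahydro-1H-benzo[c]chromene-1,6(2H)-dione (not isolated) | CC1=C[C@@H]2C3=C(CCCC3=O)OC(=O)[C@@H]2[C@@H](c2ccc(OCOC)cc2OCOC)C1 | intermediate
15 | (1R,2S,6S)-6-[2,4-bis(methoxymethoxy)phenyl]-2-(2-hydroxy-6-oxocyclohex-1-en-1-yl)-N-methoxy-N,4-dimethylcyclohex-3-ene-1-carboxamide | CC1=C[C@H](C2=C(O)CCCC2=O)[C@H](C(=O)N(C)OC)[C@@H](c2ccc(OCOC)cc2OCOC)C1 | intermediate
16 | (1R,2S,6S)-6-[2,4-bis(methoxymethoxy)phenyl]-N-methoxy-2-[2-(methoxymethoxy)-6-oxocyclohex-1-en-1-yl]-N,4-dimethylcyclohex-3-ene-1-carboxamide | CC1=C[C@H](C2=C(OCOC)CCCC2=O)[C@H](C(=O)N(C)OC)[C@@H](c2ccc(OCOC)cc2OCOC)C1 | intermediate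
17 | (E)-3-[2,4-bis(methoxymethoxy)phenyl]prop-2-enal | O=C/C=C/c1ccc(OCOC)cc1OCOC | intermediate
18 | kinetic lithium enolate of 16, enolised toward the ring CH2 next to the ketone (not isolated) | CC1=C[C@H](C2=C(OCOC)CCC=C2O[Li])[C@H](C(=O)N(C)OC)[C@@H](c2ccc(OCOC)cc2OCOC)C1 | intermediate
19 | aldol adduct: 16 carrying an (E)-3-[2,4-bis(methoxymethoxy)phenyl]-1-hydroxyprop-2-en-1-yl group on the ring carbon next to the ketone (epimer mixture at the two new centres) | CC1=C[C@H](C2=C(OCOC)CCC(C(O)/C=C/c3ccc(OCOC)cc3OCOC)C2=O)[C@H](C(=O)N(C)OC)[C@@H](c2ccc(OCOC)cc2OCOC)C1 | intermediate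
20 | β-diketone (enol form): 16 carrying an (E)-3-[2,4-bis(methoxymethoxy)phenyl]prop-2-enoyl group on the ring carbon next to the ketone | CC1=C[C@H](C2=C(OCOC)CCC(C(=O)/C=C/c3ccc(OCOC)cc3OCOC)=C2O)[C@H](C(=O)N(C)OC)[C@@H](c2ccc(OCOC)cc2OCOC)C1 | intermediate
21 | 2-iodobenzene-1,3-diol | Oc1cccc(O)c1I | starting material
22 | 2-iodo-1,3-bis(methoxymethoxy)benzene | COCOc1cccc(OCOC)c1I | intermediate
23 | 3-methylbut-1-yne | CC(C)C#C | starting material
24 | (E)-4,4,5,5-tetramethyl-2-(3-methylbut-1-en-1-yl)-1,3,2-dioxaborolane | CC(C)/C=C/B1OC(C)(C)C(C)(C)O1 | intermediate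
25 | 1,3-bis(methoxymethoxy)-2-[(E)-3-methylbut-1-en-1-yl]benzene | COCOc1cccc(OCOC)c1/C=C/C(C)C | intermediate
26 | {2,4-bis(methoxymethoxy)-3-[(E)-3-methylbut-1-en-1-yl]phenyl}lithium (not isolated) | [Li]c1ccc(OCOC)c(/C=C/C(C)C)c1OCOC | intermediate
27 | lithium enolate of β-diketone 20 (not isolated) | CC1=C[C@H](C2=C(OCOC)CCC(C(=O)/C=C/c3ccc(OCOC)cc3OCOC)=C2O[Li])[C@H](C(=O)N(C)OC)[C@@H](c2ccc(OCOC)cc2OCOC)C1 | intermediate
28 | aryl ketone: 20 with the N-methoxy-N-methylcarboxamide replaced by a 2,4-bis(methoxymethoxy)-3-[(E)-3-methylbut-1-en-1-yl]benzoyl group, (1R,2S,6S) | CC1=C[C@H](C2=C(OCOC)CCC(C(=O)/C=C/c3ccc(OCOC)cc3OCOC)=C2O)[C@H](C(=O)c2ccc(OCOC)c(/C=C/C(C)C)c2OCOC)[C@@H](c2ccc(OCOC)cc2OCOC)C1 | intermediate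
29 | selenide: diketo form of 28 with a phenylseleno group on the carbon between the two carbonyls (not isolated) | CC1=C[C@H](C2=C(OCOC)CCC([Se]c3ccccc3)(C(=O)/C=C/c3ccc(OCOC)cc3OCOC)C2=O)[C@H](C(=O)c2ccc(OCOC)c(/C=C/C(C)C)c2OCOC)[C@@H](c2ccc(OCOC)cc2OCOC)C1 | intermediate
30 | selenoxide of 29 (not isolated) | CC1=C[C@H](C2=C(OCOC)CCC([Se](=O)c3ccccc3)(C(=O)/C=C/c3ccc(OCOC)cc3OCOC)C2=O)[C@H](C(=O)c2ccc(OCOC)c(/C=C/C(C)C)c2OCOC)[C@@H](c2ccc(OCOC)cc2OCOC)C1 | intermediate
31 | artonin C heptakis(methoxymethyl) ether (ring A hydroxyl next to the chalcone carbonyl free), (1S,5S,6R) at the cyclohex-2-en-1-yl unit | CC1=C[C@H](c2c(O)c(C(=O)/C=C/c3ccc(OCOC)cc3OCOC)ccc2OCOC)[C@H](C(=O)c2ccc(OCOC)c(/C=C/C(C)C)c2OCOC)[C@@H](c2ccc(OCOC)cc2OCOC)C1 | intermediate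
32 | artonin C, (E)-1-{3-[(1S,5S,6R)-6-{2,4-dihydroxy-3-[(E)-3-methylbut-1-en-1-yl]benzoyl}-5-(2,4-dihydroxyphenyl)-3-methylcyclohex-2-en-1-yl]-2,4-dihydroxyphenyl}-3-(2,4-dihydroxyphenyl)prop-2-en-1-one | CC1=C[C@H](c2c(O)ccc(C(=O)/C=C/c3ccc(O)cc3O)c2O)[C@H](C(=O)c2ccc(O)c(/C=C/C(C)C)c2O)[C@@H](c2ccc(O)cc2O)C1 | target

**Step count**

Total step count: 20.
Longest linear sequence: 14 steps (steps 1–3, 6–11, 13, 14, 18–20).

**Steps most likely to fail**

1. Step 6 (key cycloaddition). The methyl group at the reacting C6 terminus of the pyrone may slow bond formation, so that long heating lets loss of CO2 from the adduct, polymerisation of the styrene and erosion of the endo preference take over. The fallback sets out from 6-methyl-2-pyrone 3 and comes back at lactone 11. Bromination with two equivalents of bromine and then Et3N should give 3,5-dibromo-6-methyl-2H-pyran-2-one F1, a more electron-poor diene of the type known to add styrenes well below 100 °C with high endo selectivity. Cycloaddition with styrene 8 would give the racemic endo dibromo lactone F2. Excess Bu3SnH with AIBN would remove the bridgehead and the vinylic bromine to give the racemic lactone F3, and chromatography on the chiral phase of step 7 would deliver 11.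

2. Step 9 (allylic alkylation). Ionisation of the bridged lactone is reversible, and palladium has to reach the alkene face that also carries the endo aryl group; slow alkylation would let β-hydride elimination to cyclohexadienes or attack at the methyl-bearing terminus compete. The fallback sets out from lactone 11 and comes back at Weinreb amide 15. Aminolysis of the lactone with the magnesium amide from MeNHOMe·HCl and iPrMgCl should give the hydroxy Weinreb amide F4, a tertiary allylic alcohol cis to the amide. Its lithium alkoxide (LiN(SiMe3)2) and methyl chloroformate give the methyl carbonate F5. Pd(PPh3)4 and dione 12 then effect a Tsuji–Trost alkylation in which ionisation is made irreversible by loss of CO2 and the methoxide set free deprotonates the dione. The stereochemical course (two inversions) is unchanged and the product is 15, so step 10 is not needed.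

3. Step 18 (ring B ketone). Addition of the ortho-substituted aryllithium to the flanked Weinreb amide may be slower than proton transfer (metalation of arene positions between two OMOM groups, enolisation at C4), which would consume the reagent or erode the C4 configuration. The fallback sets out from acid 13 and comes back at ketone 28. The enol lactone 14 is isolated (EDC·HCl) and opened at −78 °C by the arylmagnesium bromide F6, made from aryllithium 26 and MgBr2·OEt2; this is an acyl transfer of the Fujimoto–Belleau type with the dione enolate as leaving group, and gives the keto dione F7. MOMCl with iPr2NEt gives the enol ether F8, LiN(iPr)2 at −78 °C its kinetic lithium enolate F9, aldehyde 17 the aldol adduct F10, and Dess–Martin oxidation the diketone 28. The price is that the ring B ketone is present during enolate chemistry.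

Further compounds
F1 | step 6 | 3,5-dibromo-6-methyl-2H-pyran-2-one | Cc1oc(=O)c(Br)cc1Br
F2 | step 6 | racemic endo dibromo lactone, the 8-bromo analogue of 9 (1:1 mixture of enantiomers) | C[C@]12C(Br)=C[C@](Br)(C(=O)O1)[C@@H](c1ccc(OCOC)cc1OCOC)C2.C[C@@]12C(Br)=C[C@@](Br)(C(=O)O1)[C@H](c1ccc(OCOC)cc1OCOC)C2
F3 | step 6 | racemic endo 5-[2,4-bis(methoxymethoxy)phenyl]-1-methyl-2-oxabicyclo[2.2.2]oct-7-en-3-one (racemate of 11) | C[C@]12C=C[C@H](C(=O)O1)[C@@H](c1ccc(OCOC)cc1OCOC)C2.C[C@@]12C=C[C@@H](C(=O)O1)[C@H](c1ccc(OCOC)cc1OCOC)C2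
F4 | step 9 | (1S,4S,6S)-6-[2,4-bis(methoxymethoxy)phenyl]-4-hydroxy-N-methoxy-N,4-dimethylcyclohex-2-ene-1-carboxamide | C[C@@]1(O)C=C[C@H](C(=O)N(C)OC)[C@@H](c2ccc(OCOC)cc2OCOC)C1
F5 | step 9 | methyl carbonate of F4 | C[C@@]1(OC(=O)OC)C=C[C@H](C(=O)N(C)OC)[C@@H](c2ccc(OCOC)cc2OCOC)C1
F6 | step 18 | {2,4-bis(methoxymethoxy)-3-[(E)-3-methylbut-1-en-1-yl]phenyl}magnesium bromide | Br[Mg]c1ccc(OCOC)c(/C=C/C(C)C)c1OCOC
F7 | step 18 | keto dione: 13 with the carboxyl replaced by the 2,4-bis(methoxymethoxy)-3-[(E)-3-methylbut-1-en-1-yl]benzoyl group | CC1=C[C@H](C2=C(O)CCCC2=O)[C@H](C(=O)c2ccc(OCOC)c(/C=C/C(C)C)c2OCOC)[C@@H](c2ccc(OCOC)cc2OCOC)C1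
F8 | step 18 | methoxymethyl enol ether of F7 | CC1=C[C@H](C2=C(OCOC)CCCC2=O)[C@H](C(=O)c2ccc(OCOC)c(/C=C/C(C)C)c2OCOC)[C@@H](c2ccc(OCOC)cc2OCOC)C1
F9 | step 18 | kinetic lithium enolate of F8 | CC1=C[C@H](C2=C(OCOC)CCC=C2O[Li])[C@H](C(=O)c2ccc(OCOC)c(/C=C/C(C)C)c2OCOC)[C@@H](c2ccc(OCOC)cc2OCOC)C1
F10 | step 18 | aldol adduct of F9 with 17 (epimer mixture at the two new centres) | CC1=C[C@H](C2=C(OCOC)CCC(C(O)/C=C/c3ccc(OCOC)cc3OCOC)C2=O)[C@H](C(=O)c2ccc(OCOC)c(/C=C/C(C)C)c2OCOC)[C@@H](c2ccc(OCOC)cc2OCOC)C1
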